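Cuts: (i) one C8–CH3 bond of the gem-dimethyl carbon, which leads back to the aromatic 8-methyl-2H-chromene 12; (ii) C3–C4 and O1–C2 of the pyran ring together, with the C2-methyl group read as CH2–CHO; (iii) the aryl–CHO and aryl–acyl bonds, back to 2-methylphloroglucinol.
Enabling feature: O1 and C4 sit on the adjacent ring carbons C8a and C4a, a masked salicylaldehyde. C2, with its CH3, C3 and homoprenyl arm, is C3 of citral. C3 is therefore citral's methyl carbon (γ, nucleophilic as a dienamine) and C2 is its β-carbon (electrophilic as an iminium ion).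
Forward order: the carbocycle is bought as the arene, then acylated and formylated. The domino step closes the pyran ring and a temporary lactol ring. Decarbonylation and dehydration remove the helpers (CHO, C4–OH, lactol), and C8-methylation dearomatises the ring.
Stereochemistry: the side-chain centre comes from (R)-2-methylbutanoic acid, and C2 from the (R)-diarylprolinol silyl ether catalyst of the domino step. C4 and the lactol carbon are transient.

Key step: step 3

Assumption: (R)-2-methylbutanoic acid of high enantiomeric purity is taken as a catalogue chemical, and the 2H-pyran ring of 13 is taken not to open and reclose (racemise at C2) at or below room temperature in the dark.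

Step 1
Reactants: 1 (R)-2-methylbutanoic acid; 2 2-methylbenzene-1,3,5-triol (2-methylphloroglucinol)
Product: 4 (2R)-2-methyl-1-(2,4,6-trihydroxy-3-methylphenyl)butan-1-one, via (R)-2-methylbutanoyl chloride 3 (not isolated)
Conditions: (COCl)2, cat. DMF, CH2Cl2, 0 °C to rt; then 2, AlCl3 (4 equiv), CH2Cl2/MeNO2, 0 to 40 °C; aq. HCl
Reagents that add atoms: none
Why: Friedel–Crafts acylation of the very electron-rich triol at one of its two equivalent free positions should stop after one acylation because the chelated aryl ketone is deactivated, and the α-stereocentre is carried over from 1 because neither the acyl chloride nor the chelated ketone enolises appreciably at this temperature.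

Step 2
Reactants: 4 (2R)-2-methyl-1-(2,4,6-trihydroxy-3-methylphenyl)butan-1-one
Product: 5 2,4,6-trihydroxy-3-methyl-5-[(2R)-2-methylbutanoyl]benzaldehyde
Conditions: Cl2CHOMe (1.2 equiv), TiCl4 (3 equiv), CH2Cl2, −20 to 0 °C; then aq. HCl
Reagents that add atoms: dichloromethyl methyl ether, COC(Cl)Cl; water, O
Why: In this Rieche formylation the TiCl4-activated chloro(methoxy)methyl cation attacks the only ring C–H that is left and hydrolysis of the aryl(chloro)methyl ether gives the aldehyde, without touching the α-position of the ketone and without forming a stereocentre.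

Step 3
Reactants: 5 2,4,6-trihydroxy-3-methyl-5-[(2R)-2-methylbutanoyl]benzaldehyde; 6 citral (commercial E/Z mixture)
Product: 10 bridged tricyclic lactol (2R,4R in chroman numbering): 5,7-dihydroxy-8-methyl-6-[(2R)-2-methylbutanoyl]-2-(4-methylpent-3-enyl)chroman whose C2–CH2–CH(OH)–O–C4 bridge completes a 2,6-dioxabicyclo[3.3.1]nonane (anomeric centre unassigned), via cross-conjugated dienamine 7 (not isolated), via aldol iminium benzoate 8 (not isolated), via open hydroxy aldehyde 9 (not isolated)
Conditions: (R)-2-{bis[3,5-bis(trifluoromethyl)phenyl](trimethylsilyloxy)methyl}pyrrolidine (30 mol %), PhCO2H (30 mol %), toluene, rt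
Reagents that add atoms: none
Why: The amine condenses with either geometric isomer of 6 and loss of a proton from the C3-methyl group gives the cross-conjugated dienamine 7, whose unhindered CH2 terminus adds to the formyl carbon of 5 (vinylogous aldol, C3–C4 bond) and thereby regenerates an α,β-unsaturated iminium ion, 8, in which the phenol adds to the β-carbon (oxa-Michael, O1–C2 bond); hydrolysis to 9 and lactol closure end the cascade and release the catalyst. The closest known reaction type is the diarylprolinol silyl ether catalysed domino vinylogous aldol/oxa-Michael reaction of salicylaldehydes with β-methyl-β-alkyl enals, which gives 2,2-dialkylchroman lactols of this bridged kind. The pyran ring closes 6-exo-trig (phenol oxygen onto the C=C of the iminium ion) and the temporary lactol ring closes 6-exo-trig (C4 hydroxyl onto the freed aldehyde). C2 is set by the catalyst: the configuration formed here corresponds, for the (R)-catalyst, to 2R once CH2CHO has become CH3. C4 is tied to C2 because only the cis isomer can lactolise, the anomeric carbon is uncontrolled, and both are erased in step 4. The step needs attack through the γ-CH3 and not the γ'-CH2 or the α-carbon, which the steric openness of the exocyclic methylene secures, and closure through the hydroxyl between CHO and CH3, which is para to the ketone and hence the most acidic and the only one that cannot chelate to it; the fully substituted ring leaves no C–H for the ordinary citral–phenol condensation.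

Step 4
Reactants: 10 bridged tricyclic lactol
Product: 12 (2R)-1-[(2R)-5,7-dihydroxy-2,8-dimethyl-2-(4-methylpent-3-enyl)-2H-chromen-6-yl]-2-methylbutan-1-one, via (2R,4R)-4-hydroxychroman 11 (not isolated)
Conditions: RhCl(PPh3)3 (1.1 equiv), degassed toluene, 100 °C; then PPTS (10 mol %), 4 Å MS, 40 °C
Reagents that add atoms: none
Why: The Tsuji–Wilkinson decarbonylation acts on the equilibrium share of open aldehyde 9 (insertion into the formyl C–H bond, CO extrusion, C–H reductive elimination, quaternary C2 untouched) and turns the helper CH2CHO into the C2-methyl group at the saturated chroman stage, where C2 cannot racemise by electrocyclic opening, and the electron-rich benzylic alcohol 11 then loses water under mild acid (E1 through an o-quinone-methide-like cation) to give the C3=C4 double bond.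

Step 5
Reactants: 12 (2R)-1-[(2R)-5,7-dihydroxy-2,8-dimethyl-2-(4-methylpent-3-enyl)-2H-chromen-6-yl]-2-methylbutan-1-one
Product: 13 (2R)-5-hydroxy-2,8,8-trimethyl-6-[(2R)-2-methylbutanoyl]-2-(4-methylpent-3-enyl)-2H-chromen-7(8H)-one (target)
Conditions: NaOMe (2.2 equiv), MeI (1.5 equiv), MeOH, 0 °C to rt, dark; cold aq. citric acid
Reagents that add atoms: iodomethane, CI
Why: This is the alkylative dearomatisation of a C-methylated acylphloroglucinol (the classical entry to filicinic-acid-type gem-dimethyl triketones): in methanol the hydrogen-bonded phenoxide reacts through carbon, and C8 should be preferred over C6 and C4a because it carries the smallest substituent and its alkylation keeps both the chelated enol–ketone and the C3=C4–C4a=C8a conjugation, while no stereocentre is formed or touched.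

Compound list
1 | (R)-2-methylbutanoic acid | CC[C@@H](C)C(=O)O | starting material
2 | 2-methylbenzene-1,3,5-triol | Cc1c(O)cc(O)cc1O | starting material
3 | (R)-2-methylbutanoyl chloride | CC[C@@H](C)C(=O)Cl | intermediate
4 | (2R)-2-methyl-1-(2,4,6-trihydroxy-3-methylphenyl)butan-1-one | CC[C@@H](C)C(=O)c1c(O)cc(O)c(C)c1O | intermediate
5 | 2,4,6-trihydroxy-3-methyl-5-[(2R)-2-methylbutanoyl]benzaldehyde | CC[C@@H](C)C(=O)c1c(O)c(C)c(O)c(C=O)c1O | intermediate
6 | citral (3,7-dimethylocta-2,6-dienal, E/Z mixture) | CC(C)=CCCC(C)=CC=O | starting material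
7 | cross-conjugated (E)-dienamine of citral and the (R)-catalyst | C=C(CCC=C(C)C)/C=C/N1CCC[C@@H]1C(O[Si](C)(C)C)(c1cc(cc(c1)C(F)(F)F)C(F)(F)F)c1cc(cc(c1)C(F)(F)F)C(F)(F)F | intermediate
8 | iminium benzoate of the vinylogous aldol adduct (new CH2 arm trans to the C=N carbon) | CC[C@@H](C)C(=O)c1c(O)c(C)c(O)c([C@H](O)C/C(CCC=C(C)C)=C/C=[N+]2CCC[C@@H]2C(O[Si](C)(C)C)(c2cc(cc(c2)C(F)(F)F)C(F)(F)F)c2cc(cc(c2)C(F)(F)F)C(F)(F)F)c1O.[O-]C(=O)c1ccccc1 | intermediate
9 | (2R,4R)-4,5,7-trihydroxy-8-methyl-6-[(2R)-2-methylbutanoyl]-2-(4-methylpent-3-enyl)chroman-2-ylacetaldehyde | CC[C@@H](C)C(=O)c1c(O)c(C)c2O[C@](CC=O)(CCC=C(C)C)C[C@@H](O)c2c1O | intermediate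
10 | bridged tricyclic lactol of 9 (2R,4R; anomeric centre unassigned) | CC[C@@H](C)C(=O)c1c(O)c(C)c2O[C@]3(CCC=C(C)C)C[C@@H](OC(O)C3)c2c1O | intermediate
11 | (2R)-2-methyl-1-[(2R,4R)-4,5,7-trihydroxy-2,8-dimethyl-2-(4-methylpent-3-enyl)chroman-6-yl]butan-1-one | CC[C@@H](C)C(=O)c1c(O)c(C)c2O[C@](C)(CCC=C(C)C)C[C@@H](O)c2c1O | intermediate
12 | (2R)-1-[(2R)-5,7-dihydroxy-2,8-dimethyl-2-(4-methylpent-3-enyl)-2H-chromen-6-yl]-2-methylbutan-1-one | CC[C@@H](C)C(=O)c1c(O)c(C)c2O[C@](C)(CCC=C(C)C)C=Cc2c1O | intermediate
13 | (2R)-5-hydroxy-2,8,8-trimethyl-6-[(2R)-2-methylbutanoyl]-2-(4-methylpent-3-enyl)-2H-chromen-7(8H)-one | CC[C@@H](C)C(=O)C1=C(O)C2=C(O[C@](C)(CCC=C(C)C)C=C2)C(C)(C)C1=O | target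

Total step count: 5. Longest linear sequence: 5 steps (from 1 or 2 to 13).

Steps most likely to fail

Step 3.
- What may go wrong: addition of the dienamine may be too slow, because the formyl group is deactivated by three hydroxyl donors and two hydrogen bonds.
- Premature loss of water from the benzylic carbinol would divert ring closure into an uncatalysed oxa-6π electrocyclisation and erode the enantiomeric purity.
- Closure through the hydroxyl next to the ketone would give the wrong ring fusion.
- Fallback, from 5 back to 12: methylenation of the aldehyde of 5 with an excess of Ph3P=CH2 (phenols carried as phenoxides) would give the vinylphenol F1.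
- Geraniol and methyl chloroformate give geranyl methyl carbonate F2.
- Pd(0) with the C2-symmetric DACH-phenyl bisphosphine ligand should then alkylate the most acidic hydroxyl of F1 at the tertiary allyl terminus, giving the (R)-linalyl aryl ether F3 (asymmetric allylic O-alkylation). The ligand antipode is chosen for the R product; neryl carbonate gives the opposite sense with the same ligand.
- Ring-closing metathesis of the two vinyl groups with a second-generation ruthenium alkylidene closes C3=C4 and rejoins the route at 12.

Step 5.
- What may go wrong: O-methylation of the 5- or 7-phenoxide, or attack at C4a or C6, may outrun C8-methylation, because only two phenoxide oxygens are left to drive reaction through carbon.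
- Fallback, from 5 back to 13: the methylation is moved to 5, which still has three hydroxyls and whose other ring carbons all carry acceptors. MeI/NaOMe would give the formyl gem-dimethyl triketone F7.
- Retro-Claisen deformylation in dilute aqueous base gives (R)-2-methylbutanoylfilicinic acid F8.
- Ethylenediammonium diacetate catalysed Knoevenagel condensation of F8 with citral, followed by oxa-6π electrocyclisation, gives 13 together with its C2 epimer F9. The reversible ring closure is expected to settle on the isomer that keeps the chelated enol.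
- Preparative HPLC on a polysaccharide chiral phase removes F9, and the route is rejoined at 13.

Step 4.
- What may go wrong: the lactol may open too little for rhodium to insert.
- Alternatively, the open β-aryloxy aldehyde may expel the aryloxide by retro-oxa-Michael elimination at 100 °C, with loss of material and of configurational purity at C2.
- Fallback, from 10 back to 12: Lindgren–Pinnick oxidation of 10 (NaClO2, NaH2PO4, 2-methylbut-2-ene) and spontaneous lactonisation would give the bridged lactone F4.
- DBU expels the carboxylate from C4 through the C5-phenoxide (o-quinone methide, then tautomerisation) to give the chromen-2-ylacetic acid F5.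
- DIC and N-hydroxyphthalimide give the redox-active ester F6.
- Nickel-catalysed reductive decarboxylation in the dark (NiCl2, bipyridine-type ligand, Zn, PhSiH3) turns CH2CO2R into CH3 and rejoins the route at 12.

Further compounds
F1 | step 3 | (2R)-1-(3-ethenyl-2,4,6-trihydroxy-5-methylphenyl)-2-methylbutan-1-one | CC[C@@H](C)C(=O)c1c(O)c(C)c(O)c(C=C)c1O
F2 | step 3 | geranyl methyl carbonate | COC(=O)OC/C=C(\C)CCC=C(C)C
F3 | step 3 | (2R)-1-{4-[(3R)-3,7-dimethylocta-1,6-dien-3-yl]oxy-3-ethenyl-2,6-dihydroxy-5-methylphenyl}-2-methylbutan-1-one | CC[C@@H](C)C(=O)c1c(O)c(C)c(O[C@](C)(CCC=C(C)C)C=C)c(C=C)c1O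
F4 | step 4 | bridged lactone corresponding to lactol 10 (2R,4R) | CC[C@@H](C)C(=O)c1c(O)c(C)c2O[C@]3(CCC=C(C)C)C[C@@H](OC(=O)C3)c2c1O
F5 | step 4 | 2-{5,7-dihydroxy-8-methyl-6-[(2R)-2-methylbutanoyl]-2-(4-methylpent-3-enyl)-2H-chromen-2-yl}acetic acid (same spatial arrangement at C2 as 12; descriptor 2S) | CC[C@@H](C)C(=O)c1c(O)c(C)c2O[C@](CC(=O)O)(CCC=C(C)C)C=Cc2c1O
F6 | step 4 | N-hydroxyphthalimide ester of F5 | CC[C@@H](C)C(=O)c1c(O)c(C)c2O[C@](CC(=O)ON3C(=O)c4ccccc4C3=O)(CCC=C(C)C)C=Cc2c1O
F7 | step 5 | 2,6-dihydroxy-5,5-dimethyl-3-[(2R)-2-methylbutanoyl]-4-oxocyclohexa-2,6-diene-1-carbaldehyde | CC[C@@H](C)C(=O)C1=C(O)C(C=O)=C(O)C(C)(C)C1=O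
F8 | step 5 | (R)-2-methylbutanoylfilicinic acid (3,5-dihydroxy-6,6-dimethyl-2-[(2R)-2-methylbutanoyl]cyclohexa-2,4-dien-1-one) | CC[C@@H](C)C(=O)C1=C(O)C=C(O)C(C)(C)C1=O
F9 | step 5 | (2S)-epimer of 13 | CC[C@@H](C)C(=O)C1=C(O)C2=C(O[C@@](C)(CCC=C(C)C)C=C2)C(C)(C)C1=O
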